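The complex with one exchanged is made from the starting complex and used up by the next exchange, so its amount in the ash flask tops out where those two rates are equal.

the same everywhere: gas 80 mM (held)
- ash: starting complex 1.8 M; the very flask that is asked about, followed so far
- elm: starting complex 0.90 M; run made earlier
- flask: starting complex 1.8 M; time 15 min

- ash (time / s: complex with one exchanged / %, complex with three exchanged / %, starting complex / %): 10.0: 12, 0, 88; 20.0: 14, 2, 76; 40.0: 29, 6, 57; 60.0: 30, 16, 44; 80.0: 23, 25, 34; 120: 16, 47, 18
- elm (time / min: complex with one exchanged / %, complex with three exchanged / %, starting complex / %): 0.833: 31, 13, 42; 1.33: 20, 36, 22; 2.50: 7, 78, 7; 4.00: 2, 99, 0; 6.00: 0, 100, 0; 10.0: 1, 98, 0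

(scatter of a reading: 1.5 percentage points)

* the moment within 15 min at which there is most complex with one exchanged
* the amount of complex with one exchanged, in percent of the starting complex charged, at that time

I assumed that both steps take up the same dissolved gas, each at a rate proportional to its own complex. Dividing the rate of making by the rate of using up then removes both time and the gas. What stays is the make-to-use ratio, a selectivity factor: the rate constant of making over that of using up, which at the top equals complex with one exchanged over starting complex. The mean of that quotient in the ash readings at 40.0 s and 60.0 s, on either side of the top, gave me 0.595. The peak height is this ratio raised to the power one over one minus the ratio, which gave me 27.8%, with 46.7% of the starting complex left. The ash readings of starting complex passed that amount shortly before 60.0 s.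

For this ratio to fail, the ash and elm runs, which differ in charge, would have to part in complex with one exchanged at nearly equal starting complex left. At 44% and 42% of starting complex left, the ash and elm runs read 30% and 31% of complex with one exchanged, a gap of 1 percentage point against a scatter of 1.5 points.

The forecast, reading “a sequential chain”, gave 31% at 0.85 min, and my peak stood lower than that.

The ash flask gave 26.9% at 0.907 min.

    gas ⇌ incoming ligand, rate k1*(csat - [incoming ligand]) (kL = 0.830 s⁻¹)
    complex with two exchanged + incoming ligand → leaving ligand + complex with three exchanged (k = 0.630 M⁻¹ s⁻¹)
    complex with one exchanged + incoming ligand → leaving ligand + complex with two exchanged (k = 0.550 M⁻¹ s⁻¹)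
    starting complex + incoming ligand → leaving ligand + complex with one exchanged (k = 0.310 M⁻¹ s⁻¹)

At that moment the ash flask held 26.9% of complex with one exchanged against 47.7% of starting complex, a quotient of 0.564, and the constant of making, 0.31 M⁻¹ s⁻¹, over that of using up, 0.55 M⁻¹ s⁻¹, is 0.564. Carried to the elm flask, with half the charge, my ratio of 0.595 gave a peak of 27.8% there too, and the highest amount of complex with one exchanged in the elm run, without the scatter, was 26.9%.

The data are simulated from invented constants, noise included.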